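Numbering: labdane numbers for the acid half, primed numbers for the alcohol half; the central cyclohexene is C12–C13(=C14)–C15–C15′–C14′, with C11 on C12, methyl C16 on C13 and C13′ on C14′.
Retrosynthetic cuts: C14′–C13′ (ring CH to the trisubstituted C13′=C12′ alkene carbon) by a Zweifel olefination in which boron is a temporary bridge between the two halves; then C13=C14 (ring-closing metathesis), C12–C14′ and C12–C13 (two lithiation–borylation homologations), C12′=C13′ (iodo-Wittig), and the C12=C13 bond of 4-epi-trans-communic acid (ozonolysis).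
Forward order: one C16 aldehyde from the natural acid feeds both halves; on the acid half C13 and then C14′ are attached to C12 through boron, the central ring is closed by metathesis with boron left on C14′, the alcohol half becomes a Z alkenyl iodide, the two fragments are joined, and both silicon groups are removed last.
Stereochemistry: the eight decalin centres (4R,5R,9S,10R and 4′R,5′R,9′S,10′R) come from the natural acid; C12 is set with (−)-sparteine and C14′ with (+)-sparteine in the two carbenoid homologations (cis on the ring); C14′ migrates from boron to C13′ with retention, and the E alkene follows from the Z iodide by anti migration and anti elimination.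
Enabling feature: C14′ is a secondary sp3 carbon of the central ring bonded directly to C13′ of a trisubstituted alkene, the retron of a stereospecific boronate 1,2-shift followed by boron–iodine elimination.

Key step: step 12

Assumption: 4-epi-trans-communic acid (the C4 epimer of trans-communic acid, carboxyl on C18) is taken as a purchasable isolated diterpenoid, and both sparteine enantiomers are bought; the decalin configuration of 1 is unchanged in every compound below.

Step 1
Reactants: 1 4-epi-trans-communic acid
Product: 2 2-(trimethylsilyl)ethyl 4-epi-trans-communate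
Conditions: Me3SiCH2CH2OH, PPh3, DIAD, THF, 0 °C to rt
Reagents that add atoms: 2-(trimethylsilyl)ethanol, C[Si](C)(C)CCO
Why: Mitsunobu esterification: the phosphonium-activated primary alcohol is displaced by the hindered C18 carboxylate, so no attack at the shielded acyl carbon is needed and no stereocentre is touched.

Step 2
Reactants: 2 2-(trimethylsilyl)ethyl 4-epi-trans-communate
Product: 3 2-(trimethylsilyl)ethyl 12-oxo-13,14,15,16-tetranorlabd-8(17)-en-18-oate
Conditions: O3 (1.0 equiv, as CH2Cl2 solution), CH2Cl2, −78 °C; then PPh3, −78 °C to rt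
Reagents that add atoms: ozone, [O-][O+]=O
Why: Ozonolysis: with one equivalent of ozone the electron-rich trisubstituted C12=C13 bond of the conjugated diene should be cleaved in preference to the shielded 1,1-disubstituted C8=C17 methylene, as is known for communic acid esters, giving the C12 aldehyde without forming a stereocentre.

Step 3
Reactants: 3 2-(trimethylsilyl)ethyl 12-oxo-13,14,15,16-tetranorlabd-8(17)-en-18-oate
Product: 4 2-(trimethylsilyl)ethyl 12-hydroxy-13,14,15,16-tetranorlabd-8(17)-en-18-oate
Conditions: NaBH4, MeOH, 0 °C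
Reagents that add atoms: none
Why: Borohydride reduction of the aldehyde to the primary alcohol; the neopentyl-type C18 ester and the alkene do not react with NaBH4 at 0 °C.

Step 4
Reactants: 4 2-(trimethylsilyl)ethyl 12-hydroxy-13,14,15,16-tetranorlabd-8(17)-en-18-oate
Product: 5 2-(trimethylsilyl)ethyl 12-(N,N-diisopropylcarbamoyloxy)-13,14,15,16-tetranorlabd-8(17)-en-18-oate
Conditions: i-Pr2NCOCl, Et3N, DMAP (cat.), CH2Cl2, reflux
Reagents that add atoms: N,N-diisopropylcarbamoyl chloride, CC(C)N(C(C)C)C(Cl)=O
Why: O-Carbamoylation of the primary alcohol installs the group that directs the next lithiation and then serves as leaving group.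

Step 5
Reactants: 5 2-(trimethylsilyl)ethyl 12-(N,N-diisopropylcarbamoyloxy)-13,14,15,16-tetranorlabd-8(17)-en-18-oate; 6 isopropenylboronic acid pinacol ester
Product: 9 (12R)-allylic boronic ester (C12 carries the pinacolboryl group and a prop-1-en-2-yl group), via (12S)-12-lithio carbamate 7 (not isolated), via C12 boronate complex 8 (not isolated)
Conditions: s-BuLi, (−)-sparteine, Et2O, −78 °C; then 6; −78 °C to 35 °C
Reagents that add atoms: none
Why: Lithiation–borylation (sparteine-mediated carbamate deprotonation, then 1,2-metallate rearrangement): s-BuLi/(−)-sparteine removes the pro-S hydrogen at C12, boron takes the place of lithium with retention and the isopropenyl group shifts from boron to C12 with inversion as the carbamate leaves, which sets C12 as R under reagent control.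

Step 6
Reactants: 10 pent-4-en-1-ol
Product: 11 pent-4-en-1-yl N,N-diisopropylcarbamate
Conditions: i-Pr2NCOCl, Et3N, CH2Cl2, reflux
Reagents that add atoms: N,N-diisopropylcarbamoyl chloride, CC(C)N(C(C)C)C(Cl)=O
Why: O-Carbamoylation of a primary alcohol, as in step 4.

Step 7
Reactants: 9 (12R)-allylic boronic ester; 11 pent-4-en-1-yl N,N-diisopropylcarbamate
Product: 14 (12S,14′S)-open-chain boronic ester (C12 carries prop-1-en-2-yl and the 1-(pinacolboryl)pent-4-en-1-yl chain), via (R)-1-lithiopent-4-enyl carbamate 12 (not isolated), via C14′ boronate complex 13 (not isolated)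
Conditions: 11, s-BuLi, (+)-sparteine, Et2O, −78 °C; then 9; −78 °C to 35 °C
Reagents that add atoms: none
Why: Lithiation–borylation homologation of a secondary boronic ester: the (R)-lithio carbamate formed with (+)-sparteine adds to boron and the allylic C12 group migrates with retention at C12 and inversion at the carbenoid carbon, which sets C14′ as S under reagent control and leaves boron on C14′.

Step 8
Reactants: 14 (12S,14′S)-open-chain boronic ester
Product: 15 fragment A [2-(trimethylsilyl)ethyl 11-[(1S,6S)-2-methyl-6-(pinacolboryl)cyclohex-2-en-1-yl]-12,13,14,15,16-pentanorlabd-8(17)-en-18-oate; C11 and boron cis]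
Conditions: RuCl2(=CHPh)(PCy3)(H2IMes) (second-generation Grubbs catalyst, cat.), CH2Cl2, 40 °C
Reagents that add atoms: none
Why: Ring-closing metathesis of the isopropenyl and vinyl groups closes the central cyclohexene at C13=C14 with loss of ethene; six-ring closure to a trisubstituted alkene is fast, the hindered C8=C17 methylene and the C–B bond stay out, and the cis relation of C11 and boron follows from the centres set in steps 5 and 7.

Step 9
Reactants: 3 2-(trimethylsilyl)ethyl 12-oxo-13,14,15,16-tetranorlabd-8(17)-en-18-oate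
Product: 16 2-(trimethylsilyl)ethyl (12′Z)-13′-iodo-14′,15′-dinorlabda-8′(17′),12′-dien-18′-oate
Conditions: EtPPh3Br, n-BuLi, THF; I2, −78 °C; NaN(SiMe3)2, −20 °C; then 3, −78 °C to rt
Reagents that add atoms: ethyltriphenylphosphonium bromide, CC[P+](c1ccccc1)(c1ccccc1)c1ccccc1.[Br-]; iodine, II
Why: Stork–Zhao olefination (Wittig reaction of an α-iodo ylide): the kinetically controlled oxaphosphetane gives the Z alkenyl iodide with iodine cis to C11′, and the hindered ester is not attacked.

Step 10
Reactants: 16 2-(trimethylsilyl)ethyl (12′Z)-13′-iodo-14′,15′-dinorlabda-8′(17′),12′-dien-18′-oate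
Product: 17 (12′Z)-13′-iodo-14′,15′-dinorlabda-8′(17′),12′-dien-18′-ol
Conditions: i-Bu2AlH, CH2Cl2, −78 to 0 °C
Reagents that add atoms: none
Why: Hydride reduction of the ester to the primary C18′ alcohol; the alkenyl iodide and the exocyclic alkene are stable to i-Bu2AlH at this temperature.

Step 11
Reactants: 17 (12′Z)-13′-iodo-14′,15′-dinorlabda-8′(17′),12′-dien-18′-ol
Product: 18 fragment B [18′-O-tert-butyldimethylsilyl ether of 17]
Conditions: TBSCl, imidazole, DMF, 40 °C
Reagents that add atoms: tert-butyldimethylsilyl chloride, CC(C)(C)[Si](C)(C)Cl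
Why: Silyl ether formation protects the neopentyl alcohol so that the alkenyllithium of step 12 is not quenched.

Step 12
Reactants: 15 fragment A; 18 fragment B
Product: 22 protected dimer [18′-O-TBS ether 2-(trimethylsilyl)ethyl ester of the target], via (12′Z)-alkenyllithium 19 (not isolated), via alkenyl boronate complex 20 (not isolated), via β-iodoboronic ester 21 (not isolated)
Conditions: 18, t-BuLi (2 equiv), THF, −78 °C; then 15; then I2, THF; then NaOMe, MeOH, −78 °C to rt
Reagents that add atoms: none
Why: Zweifel olefination: iodine–lithium exchange on 18 gives the Z alkenyllithium 19 with retention, which adds to the boron of 15; iodine then forms an iodonium ion on C13′=C12′, C14′ shifts from boron to C13′ anti to iodine, and methoxide triggers anti elimination of boron and iodide from 21. The closest known reaction type is the Zweifel coupling of enantioenriched secondary boronic esters with 1,2-disubstituted alkenyllithiums to give trisubstituted alkenes. No ring is closed. No new stereocentre remains in the product: C14′ migrates with retention, so its S configuration and the cis relation to C12 come from 15, and the two centres of 21 are destroyed in the elimination. The E geometry (ring carbon trans to C11′) is required and is secured by the Z geometry of 19, because anti migration followed by anti elimination inverts the alkene geometry. Chemoselectivity for boron over the hindered C18 ester is secured by the fast formation of the boronate complex at −78 °C.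

Step 13
Reactants: 22 protected dimer
Product: 23 CNP0316988.1
Conditions: TBAF, THF, rt to 45 °C; then dilute aq HCl to pH 4
Reagents that add atoms: none
Why: Fluoride-induced desilylation: the TBS ether is cleaved at silicon and the 2-(trimethylsilyl)ethyl ester by attack at silicon and β-elimination (ethene and Me3SiF), so the hindered C18 carbonyl need not be attacked and the acid-sensitive exocyclic alkenes and all stereocentres are left alone.

Compound list
1 | 4-epi-trans-communic acid, (4R,5R,9S,10R)-labda-8(17),12E,14-trien-18-oic acid | C=C1CC[C@@H]2[C@](C)(CCC[C@@]2(C)C(=O)O)[C@H]1C/C=C(\C)C=C | starting material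
2 | 2-(trimethylsilyl)ethyl 4-epi-trans-communate | C=C1CC[C@@H]2[C@](C)(CCC[C@@]2(C)C(=O)OCC[Si](C)(C)C)[C@H]1C/C=C(\C)C=C | intermediate
3 | 2-(trimethylsilyl)ethyl 12-oxo-13,14,15,16-tetranorlabd-8(17)-en-18-oate (C12 aldehyde) | C=C1CC[C@@H]2[C@](C)(CCC[C@@]2(C)C(=O)OCC[Si](C)(C)C)[C@H]1CC=O | intermediate
4 | 2-(trimethylsilyl)ethyl 12-hydroxy-13,14,15,16-tetranorlabd-8(17)-en-18-oate | C=C1CC[C@@H]2[C@](C)(CCC[C@@]2(C)C(=O)OCC[Si](C)(C)C)[C@H]1CCO | intermediate
5 | 2-(trimethylsilyl)ethyl 12-(N,N-diisopropylcarbamoyloxy)-13,14,15,16-tetranorlabd-8(17)-en-18-oate | C=C1CC[C@@H]2[C@](C)(CCC[C@@]2(C)C(=O)OCC[Si](C)(C)C)[C@H]1CCOC(=O)N(C(C)C)C(C)C | intermediate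
6 | isopropenylboronic acid pinacol ester | CC(=C)B1OC(C)(C)C(C)(C)O1 | starting material
7 | (12S)-12-lithio carbamate, not isolated (sparteine ligand omitted) | C=C1CC[C@@H]2[C@](C)(CCC[C@@]2(C)C(=O)OCC[Si](C)(C)C)[C@H]1C[C@H]([Li])OC(=O)N(C(C)C)C(C)C | intermediate
8 | C12 boronate complex, not isolated (boron on C12 carries pinacolate and isopropenyl; lithium salt) | C=C1CC[C@@H]2[C@](C)(CCC[C@@]2(C)C(=O)OCC[Si](C)(C)C)[C@H]1C[C@H]([B-]1(C(C)=C)OC(C)(C)C(C)(C)O1)OC(=O)N(C(C)C)C(C)C.[Li+] | intermediate
9 | (12R)-allylic boronic ester: C12 carries 4,4,5,5-tetramethyl-1,3,2-dioxaborolan-2-yl and prop-1-en-2-yl | C=C1CC[C@@H]2[C@](C)(CCC[C@@]2(C)C(=O)OCC[Si](C)(C)C)[C@H]1C[C@@H](B1OC(C)(C)C(C)(C)O1)C(C)=C | intermediate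
10 | pent-4-en-1-ol | C=CCCCO | starting material
11 | pent-4-en-1-yl N,N-diisopropylcarbamate | C=CCCCOC(=O)N(C(C)C)C(C)C | intermediate
12 | (R)-1-lithiopent-4-enyl N,N-diisopropylcarbamate, not isolated (sparteine ligand omitted) | C=CCC[C@@H]([Li])OC(=O)N(C(C)C)C(C)C | intermediate
13 | C14′ boronate complex, not isolated (boron bridges C12 and the carbamate-bearing C14′; lithium salt) | C=C1CC[C@@H]2[C@](C)(CCC[C@@]2(C)C(=O)OCC[Si](C)(C)C)[C@H]1C[C@@H]([B-]1(OC(C)(C)C(C)(C)O1)[C@H](CCC=C)OC(=O)N(C(C)C)C(C)C)C(C)=C.[Li+] | intermediate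
14 | (12S,14′S)-open-chain boronic ester: C12 carries prop-1-en-2-yl and (1S)-1-(pinacolboryl)pent-4-en-1-yl | C=C1CC[C@@H]2[C@](C)(CCC[C@@]2(C)C(=O)OCC[Si](C)(C)C)[C@H]1C[C@@H]([C@H](CCC=C)B1OC(C)(C)C(C)(C)O1)C(C)=C | intermediate
15 | fragment A: 2-(trimethylsilyl)ethyl 11-[(1S,6S)-2-methyl-6-(pinacolboryl)cyclohex-2-en-1-yl]-12,13,14,15,16-pentanorlabd-8(17)-en-18-oate (cis) | C=C1CC[C@@H]2[C@](C)(CCC[C@@]2(C)C(=O)OCC[Si](C)(C)C)[C@H]1C[C@@H]1C(C)=CCC[C@@H]1B1OC(C)(C)C(C)(C)O1 | intermediate
16 | 2-(trimethylsilyl)ethyl (12′Z)-13′-iodo-14′,15′-dinorlabda-8′(17′),12′-dien-18′-oate | C/C(I)=C/C[C@H]1C(=C)CC[C@H]2[C@](C)(C(=O)OCC[Si](C)(C)C)CCC[C@]12C | intermediate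
17 | (12′Z)-13′-iodo-14′,15′-dinorlabda-8′(17′),12′-dien-18′-ol | C/C(I)=C/C[C@H]1C(=C)CC[C@H]2[C@](C)(CO)CCC[C@]12C | intermediate
18 | fragment B: 18′-O-tert-butyldimethylsilyl ether of 17 | C/C(I)=C/C[C@H]1C(=C)CC[C@H]2[C@](C)(CO[Si](C)(C)C(C)(C)C)CCC[C@]12C | intermediate
19 | (12′Z)-13′-lithio analogue of 18, not isolated | C/C([Li])=C/C[C@H]1C(=C)CC[C@H]2[C@](C)(CO[Si](C)(C)C(C)(C)C)CCC[C@]12C | intermediate
20 | alkenyl boronate complex of 19 and 15, not isolated (boron on C14′ and C13′; lithium salt) | C=C1CC[C@@H]2[C@](C)(CCC[C@@]2(C)C(=O)OCC[Si](C)(C)C)[C@H]1C[C@@H]1C(C)=CCC[C@@H]1[B-]1(OC(C)(C)C(C)(C)O1)/C(C)=C\C[C@H]1C(=C)CC[C@H]2[C@](C)(CO[Si](C)(C)C(C)(C)C)CCC[C@]12C.[Li+] | intermediate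
21 | β-iodoboronic ester, not isolated (C13′ carries C14′, methyl and boron; C12′ carries iodine; anti adduct) | C=C1CC[C@@H]2[C@](C)(CCC[C@@]2(C)C(=O)OCC[Si](C)(C)C)[C@H]1C[C@@H]1C(C)=CCC[C@@H]1[C@](C)(B1OC(C)(C)C(C)(C)O1)[C@H](I)C[C@H]1C(=C)CC[C@H]2[C@](C)(CO[Si](C)(C)C(C)(C)C)CCC[C@]12C | intermediate
22 | protected dimer: (12S,14′S,12′E) skeleton of the target as 2-(trimethylsilyl)ethyl ester and 18′-O-TBS ether | C=C1CC[C@@H]2[C@](C)(CCC[C@@]2(C)C(=O)OCC[Si](C)(C)C)[C@H]1C[C@@H]1C(C)=CCC[C@@H]1/C(C)=C/C[C@H]1C(=C)CC[C@H]2[C@](C)(CO[Si](C)(C)C(C)(C)C)CCC[C@]12C | intermediate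
23 | CNP0316988.1: (12S,14′S,12′E) dimer with C18 carboxylic acid and C18′ primary alcohol | C=C1CC[C@@H]2[C@](C)(CCC[C@@]2(C)C(=O)O)[C@H]1C[C@@H]1C(C)=CCC[C@@H]1/C(C)=C/C[C@H]1C(=C)CC[C@H]2[C@](C)(CO)CCC[C@]12C | target

Total step count: 13 (12 on the diterpene skeleton and 1 reagent preparation, step 6).
Longest linear sequence: 9 steps (1, 2, 3, 4, 5, 7, 8, 12, 13).

Steps most likely to fail

Step 5. What may go wrong: during the slow sparteine-mediated deprotonation s-BuLi may add to the C18 ester, or lithiation may stay incomplete, which lowers conversion and the selectivity at C12. The fallback makes the C12–B centre without an organolithium on the diterpene. It sets out from 3: Wittig olefination with ethyl 2-(triphenylphosphoranylidene)propanoate (toluene, 80 °C) should give the (E)-enoate F1. Reduction with i-Bu2AlH (CH2Cl2, −78 °C) should take the conjugated ethyl ester in preference to the hindered C18 ester and give the allylic alcohol F2. ClCO2Me and pyridine give the methyl carbonate F3. Copper-catalysed γ-selective (SN2′) borylation with B2pin2 (CuCl, NaOt-Bu, chiral bisphosphine or N-heterocyclic carbene ligand chosen for the 12R product, THF, 0 °C) then places boron on C12 with transposition of the alkene and returns to the route at 9.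

Step 7. What may go wrong: the boronate complex from the α-branched allylic boronic ester may form slowly or reversibly, so that the lithiated carbamate decomposes before the 1,2-shift. The fallback is a Matteson homologation and sets out from 9: LiCHCl2 (from CH2Cl2 and n-BuLi, THF, −100 °C) followed by ZnCl2 inserts a chloromethine unit into the C12–B bond to give the α-chloroboronic ester F4. But-3-enylmagnesium bromide then displaces chloride with inversion through the boronate complex and returns at 14. In this variant C14′ is controlled only by the neighbouring C12 centre, so the C14′ epimers, being diastereomers, are separated by chromatography at F4 or at 14.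

Step 12. What may go wrong: the α-branched alkenyllithium may add slowly to the hindered ring boronic ester, so that 19 is protonated and 15 recovered, or the elimination may be incomplete. The fallback moves the coupling in front of the ring closure. It sets out from 14 and 18: 19 (from 18 and t-BuLi) is added to the less hindered open-chain boronic ester 14, and I2 then NaOMe should give the open-chain coupling product F5 with the C14′–C13′ bond and the E alkene in place. Ring-closing metathesis of the isopropenyl and vinyl groups of F5 with RuCl2(=CHPh)(PCy3)(H2IMes) (CH2Cl2, 40 °C) closes the central ring and returns at 22.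

Further compounds
F1 | step 5 | (E)-enoate: C12 aldehyde of 3 extended to CH=C(CH3)CO2Et | C=C1CC[C@@H]2[C@](C)(CCC[C@@]2(C)C(=O)OCC[Si](C)(C)C)[C@H]1C/C=C(\C)C(=O)OCC
F2 | step 5 | (E)-allylic alcohol from F1 | C=C1CC[C@@H]2[C@](C)(CCC[C@@]2(C)C(=O)OCC[Si](C)(C)C)[C@H]1C/C=C(\C)CO
F3 | step 5 | (E)-allylic methyl carbonate from F2 | C=C1CC[C@@H]2[C@](C)(CCC[C@@]2(C)C(=O)OCC[Si](C)(C)C)[C@H]1C/C=C(\C)COC(=O)OC
F4 | step 7 | α-chloroboronic ester: chloro(pinacolboryl)methyl group on C12 of the 9 skeleton | C=C1CC[C@@H]2[C@](C)(CCC[C@@]2(C)C(=O)OCC[Si](C)(C)C)[C@H]1C[C@@H]([C@@H](Cl)B1OC(C)(C)C(C)(C)O1)C(C)=C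
F5 | step 12 | open-chain coupling product: 22 before ring closure, with isopropenyl on C12 and but-3-enyl on C14′ | C=C1CC[C@@H]2[C@](C)(CCC[C@@]2(C)C(=O)OCC[Si](C)(C)C)[C@H]1C[C@@H]([C@H](CCC=C)/C(C)=C/C[C@H]1C(=C)CC[C@H]2[C@](C)(CO[Si](C)(C)C(C)(C)C)CCC[C@]12C)C(C)=C
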